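The route cuts both butenolides (rings B and C) of the C2-symmetric dispiro core at C4–Br, C3–C7 and O1–C2. Each ring hides a β-bromo Baylis–Hillman motif: bromine on C4, carbinol C7 on C3, and the oxygen of spiro C5 held cis to the C2 carboxyl. One operation therefore adds bromide and butanal to both arms of a bis-ynoate and closes both lactones. This forms four skeletal bonds, two rings and both C7 centres. The precursor is the resolved, all-trans 3,4-dibromocyclobutane (ring A). It bears a methyl propiolate arm and a triethylsilyl-masked tertiary oxygen on each of C5 and C5', so no hydroxyl proton can quench the bromoallenolates.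

Key step: step 5

Numbering: in each butenolide O1, C2 (C=O), C3, C4 (C–Br) and C5 (spiro carbon). C6 is the cyclobutane CHBr next to C5, C7 the side-chain carbinol, and C8–C10 the propyl group. Primes mark the second half. Ring A is the cyclobutane (C5, C5', C6', C6), and rings B and C are the butenolides.

Remark on the chemistry: the core is C2-symmetric, so its two arms are homotopic and (7S,7'R) and (7R,7'S) describe one and the same compound. The target is (5S,5'S,6R,6'R,7S,7'R), with the two ring oxygens trans to each other and each C6 bromine trans to the oxygen on the neighbouring C5.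

Step 1
Reactants: 1 1,2-bis(trimethylsilyloxy)cyclobut-1-ene
Product: 2 cyclobutane-1,2-dione
Conditions: Br2 (1.0 equiv), pentane, −60 °C to rt; crystallised cold under N2
Reagents that add atoms: none
Why: Electrophilic bromination of the bis-silyl enediol ether with loss of two bromosilanes is the standard oxidative unmasking of an acyloin-derived enediol to the strained 1,2-dione, and no stereocentre is created.

Step 2
Reactants: 2 cyclobutane-1,2-dione
Product: 4 cyclobut-3-ene-1,2-dione, via 3-bromocyclobutane-1,2-dione 3 (not isolated)
Conditions: Br2 (1.0 equiv), CH2Cl2, 0 °C, N2 sweep; n-Bu3N (1.05 equiv), Et2O, −30 to 0 °C; filtration, sublimation, stored cold and dark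
Reagents that add atoms: none
Why: Acid-catalysed α-bromination puts bromine on a carbon that is β to the other carbonyl, so a hindered tertiary amine should trigger E1cB dehydrobromination, the tactic that turns 3-bromocyclobutanone into cyclobutenone, and no stereocentre remains.

Step 3
Reactants: 4 cyclobut-3-ene-1,2-dione; 5 methyl propiolate
Product: 9 racemic dimethyl 3,3'-[(1S*,2S*,3R*,4R*)-3,4-dibromo-1,2-bis(triethylsilyloxy)cyclobutane-1,2-diyl]bis(prop-2-ynoate), via chloromagnesium acetylide 6 (not isolated), via bis(chloromagnesium) dialkoxide 7 (not isolated), via cyclobutene bis(triethylsilyl ether) 8 (not isolated)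
Conditions: 5 (2.6 equiv), TMPMgCl·LiCl (2.6 equiv), THF, −40 °C; 4, −78 to −40 °C; TESOTf (3 equiv), −78 to −30 °C; cold aq. citric acid wash, pentane, kept below 0 °C; Br2 (1.1 equiv), CH2Cl2, −60 to −20 °C, dark; chromatography
Reagents that add atoms: triethylsilyl trifluoromethanesulfonate (TESOTf), CC[Si](CC)(CC)OS(=O)(=O)C(F)(F)F; bromine, BrBr
Why: This is a double 1,2-alkynylation of Grignard type, a silyl triflate capture and an electrophilic anti-dibromination in sequence, in which the first magnesium alkoxide chelates the remaining carbonyl and delivers the second acetylide to its own face to set the trans (C2) C5/C5' diol, the covalent magnesium alkoxides and the low temperature hold back conrotatory opening of the trans-3,4-dioxygenated cyclobutene, and bromide opens the bromonium ion (both alkene faces are equivalent by C2) at the carbon whose rear side is flanked by the slim alkyne rather than by OSiEt3, so that each bromine ends trans to its neighbouring oxygen while the electron-poor ynoates ignore Br2.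

Step 4
Reactants: 9 racemic dibromo bis-ynoate bis(triethylsilyl ether)
Product: 10 dimethyl 3,3'-[(1S,2S,3R,4R)-3,4-dibromo-1,2-bis(triethylsilyloxy)cyclobutane-1,2-diyl]bis(prop-2-ynoate)
Conditions: preparative SFC, amylose tris(3,5-dimethylphenylcarbamate) phase, CO2/i-PrOH
Reagents that add atoms: none
Why: Chromatographic resolution on a polysaccharide chiral phase parts the two C2-symmetric antipodes of a thermally stable racemate without any chemistry on its base- and nucleophile-sensitive groups, and anomalous-dispersion X-ray analysis of the bromide should identify the (1S,2S,3R,4R) enantiomer that fixes C5, C5', C6 and C6' in the absolute sense.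

Step 5
Reactants: 10 (1S,2S,3R,4R)-dibromo bis-ynoate bis(triethylsilyl ether); 11 butanal
Product: 14 (5S,5'S,6R,6'R,7S,7'R)-bis(de-O-acetyl) target diol, via bis(bromomagnesium) aldolate 12 (not isolated), via desilylated tetraol diester 13 (not isolated)
Conditions: MgBr2·OEt2 (6 equiv), 11 (8 equiv), CH2Cl2, −20 °C to rt; then TsOH·H2O (4 equiv) in MeOH, 0 °C to rt; silica gel separation of the C7 diastereomers
Reagents that add atoms: magnesium bromide diethyl etherate (MgBr2·OEt2), [Mg+2].[Br-].[Br-].CCOCC
Why: MgBr2 binds ester and aldehyde, bromide adds to C4 and C4' of the ynoates, and each magnesium bromoallenolate attacks butanal through C3, which is the magnesium-halide halo-aldol (β-bromo Baylis–Hillman) reaction known for alkynoates and ynones, run here on two arms in one flask. The aldehyde reaches C3 in the plane of the C4 substituents from the bromine side, away from quaternary C5, so the ester ends cis to C5, which by the CIP rules is the E isomer (Br trans to CO2Me) and the only geometry that can lactonise, while any Z isomer should be fed back by reversible bromide addition–elimination at C4 in the bromide-rich acidic medium. Methanolic TsOH then strips both silyl groups and each tertiary C5 hydroxyl closes ring B or ring C by 5-exo-trig attack on its methyl ester with loss of methanol. The silyl ethers are needed in the first stage because a free hydroxyl would protonate the allenolate and stop at hydrobromination, and only bromide salts and a non-nucleophilic acid are used because iodide would debrominate C6/C6' and chloride would scramble the C4 halide. C7 and C7' arise in the aldol event without useful control from the remote core, so the unlike (7S,7'R) compound, which counts twice because the arms are homotopic, should hold the largest statistical share of the three diastereomers and is taken by chromatography. C5, C5', C6 and C6' take no part in any bond change.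

Step 6
Reactants: 14 (5S,5'S,6R,6'R,7S,7'R)-diol
Product: 15 target, (5S,5'S,6R,6'R,7S,7'R)-diacetate (CNP0266230.1)
Conditions: Ac2O (4 equiv), Sc(OTf)3 (2 mol %), MeCN–CH2Cl2, −20 to 0 °C
Reagents that add atoms: acetic anhydride, CC(=O)OC(C)=O
Why: Lewis-acid-catalysed acylation with Ac2O esterifies both secondary carbinols at oxygen with retention at C7 and C7', and the amine-free medium avoids addition–elimination of pyridine-type nucleophiles at the β-bromobutenolide carbons.

Compound list
1 | 1,2-bis(trimethylsilyloxy)cyclobut-1-ene | C[Si](C)(C)OC1=C(O[Si](C)(C)C)CC1 | starting material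
2 | cyclobutane-1,2-dione | O=C1CCC1=O | intermediate
3 | 3-bromocyclobutane-1,2-dione (racemic, not isolated) | O=C1CC(Br)C1=O | intermediate
4 | cyclobut-3-ene-1,2-dione | O=C1C=CC1=O | intermediate
5 | methyl propiolate | C#CC(=O)OC | starting material
6 | chloromagnesium acetylide of methyl propiolate (not isolated) | COC(=O)C#C[Mg]Cl | intermediate
7 | bis(chloromagnesium) dialkoxide of dimethyl 3,3'-(trans-1,2-dihydroxycyclobut-3-ene-1,2-diyl)bis(prop-2-ynoate) (racemate, relative configuration drawn, not isolated) | COC(=O)C#C[C@@]1(O[Mg]Cl)C=C[C@]1(O[Mg]Cl)C#CC(=O)OC | intermediate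
8 | dimethyl 3,3'-[trans-1,2-bis(triethylsilyloxy)cyclobut-3-ene-1,2-diyl]bis(prop-2-ynoate) (racemate, relative configuration drawn, not isolated, kept cold) | COC(=O)C#C[C@@]1(O[Si](CC)(CC)CC)C=C[C@]1(O[Si](CC)(CC)CC)C#CC(=O)OC | intermediate
9 | racemic dimethyl 3,3'-[(1S*,2S*,3R*,4R*)-3,4-dibromo-1,2-bis(triethylsilyloxy)cyclobutane-1,2-diyl]bis(prop-2-ynoate) (the enantiomer carried on is drawn) | COC(=O)C#C[C@@]1(O[Si](CC)(CC)CC)[C@@H](Br)[C@H](Br)[C@]1(O[Si](CC)(CC)CC)C#CC(=O)OC | intermediate
10 | dimethyl 3,3'-[(1S,2S,3R,4R)-3,4-dibromo-1,2-bis(triethylsilyloxy)cyclobutane-1,2-diyl]bis(prop-2-ynoate), single enantiomer, key-step precursor | COC(=O)C#C[C@@]1(O[Si](CC)(CC)CC)[C@@H](Br)[C@H](Br)[C@]1(O[Si](CC)(CC)CC)C#CC(=O)OC | intermediate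
11 | butanal | CCCC=O | starting material
12 | bis(bromomagnesium) aldolate of the (E,E)-bis[3-bromo-2-(1-hydroxybutyl)acrylate] bis(triethylsilyl ether), 7S,7'R isomer drawn (not isolated) | CCC[C@H](O[Mg]Br)/C(C(=O)OC)=C(Br)/[C@@]1(O[Si](CC)(CC)CC)[C@@H](Br)[C@H](Br)[C@]1(O[Si](CC)(CC)CC)/C(Br)=C(C(=O)OC)/[C@@H](CCC)O[Mg]Br | intermediate
13 | dimethyl (2E,2'E)-3,3'-[(1S,2S,3R,4R)-3,4-dibromo-1,2-dihydroxycyclobutane-1,2-diyl]bis[3-bromo-2-(1-hydroxybutyl)acrylate], 7S,7'R isomer drawn (not isolated) | CCC[C@H](O)/C(C(=O)OC)=C(Br)/[C@@]1(O)[C@@H](Br)[C@H](Br)[C@]1(O)/C(Br)=C(C(=O)OC)/[C@@H](CCC)O | intermediate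
14 | (5S,5'S,6R,6'R,7S,7'R)-bis(de-O-acetyl) target: dispiro bis(4-bromo-3-(1-hydroxybutyl)butenolide) on the trans-dibromocyclobutane | CCC[C@H](O)C1=C(Br)[C@@]2(OC1=O)[C@@H](Br)[C@H](Br)[C@@]21OC(=O)C([C@@H](CCC)O)=C1Br | intermediate
15 | CNP0266230.1, (5S,5'S,6R,6'R,7S,7'R)-diacetate | CCC[C@H](OC(C)=O)C1=C(Br)[C@@]2(OC1=O)[C@@H](Br)[C@H](Br)[C@@]21OC(=O)C([C@@H](CCC)OC(C)=O)=C1Br | target

Total step count: 6. Longest linear sequence: 6 steps (1 to 15).

Steps most likely to fail

Step 5. Bromide addition to the hindered internal ynoates may lag behind self-condensation of butanal, and one arm may stop at hydrobromination. Above all, the aldol event has no facial control at C7 and C7', so the unlike isomer may be hard to part from its two like epimers. The fallback replaces separation by reagent control. It sets out from 14, taken as the unseparated mixture with its C7 epimers.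
- Dess–Martin periodinane in CH2Cl2 erases both carbinol centres and gives the bis(butanoyl) diketone F1.
- BH3·SMe2 with (S)-2-methyl-CBS-oxazaborolidine in toluene at −40 °C reads the bromobutenolide as the large group and propyl as the small one. It should give the like (7R,7'R)-diol F2.
- A Mitsunobu reaction held to one equivalent each of AcOH, PPh3 and DIAD inverts either of the two homotopic carbinols and gives the (7S)-acetate (7'R)-alcohol F3. This differs clearly in polarity from recovered diol and from diacetate.
- Acetylation under the conditions of step 6 comes back to the route at 15.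

Step 3. The stabilised propiolate acetylide may add too slowly to the second carbonyl, and the trans selectivity of that addition may erode. The trans-3,4-dioxygenated cyclobutene may also open in a conrotatory sense before bromine has added. The fallback separates ring C–C bond formation from carboxylation. It sets out from 4.
- Excess HC≡CMgBr in THF at −78 to −40 °C, a far stronger yet still covalently bound nucleophile, gives the bis(bromomagnesium) diethynyl dialkoxide F4.
- Capture with TESOTf at −78 °C gives trans-3,4-diethynyl-3,4-bis(triethylsilyloxy)cyclobutene F5.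
- n-BuLi (2 equiv) at −78 °C gives the dilithium bis-acetylide F6.
- Methyl chloroformate at the same temperature comes back to the route at 8, which is brominated cold as in step 3.

Step 2. Bromination may run on to polybromides. The amine may also start polymerisation of the very electrophilic ene-dione, which is volatile and light-sensitive as well. The fallback trades the base-induced elimination for a pericyclic one. It sets out from 2.
- PhSeCl in EtOAc at rt selenenylates the enol and gives 3-(phenylselanyl)cyclobutane-1,2-dione F7.
- mCPBA (1 equiv) in CH2Cl2 at −78 °C gives the selenoxide F8.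
- Warming to 0 °C brings about base-free syn-elimination and comes back to the route at 4.

Further compounds
F1 | step 5 | (5S,5'S,6R,6'R)-bis(3-butanoyl-4-bromobutenolide) diketone | CCCC(=O)C1=C(Br)[C@@]2(OC1=O)[C@@H](Br)[C@H](Br)[C@@]21OC(=O)C(C(=O)CCC)=C1Br
F2 | step 5 | (5S,5'S,6R,6'R,7R,7'R)-diol | CCC[C@@H](O)C1=C(Br)[C@@]2(OC1=O)[C@@H](Br)[C@H](Br)[C@@]21OC(=O)C([C@@H](CCC)O)=C1Br
F3 | step 5 | (5S,5'S,6R,6'R)-(7S)-acetate (7'R)-alcohol | CCC[C@H](OC(C)=O)C1=C(Br)[C@@]2(OC1=O)[C@@H](Br)[C@H](Br)[C@@]21OC(=O)C([C@@H](CCC)O)=C1Br
F4 | step 3 | bis(bromomagnesium) dialkoxide of trans-1,2-diethynylcyclobut-3-ene-1,2-diol (racemate, relative configuration drawn) | C#C[C@@]1(O[Mg]Br)C=C[C@]1(O[Mg]Br)C#C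
F5 | step 3 | trans-3,4-diethynyl-3,4-bis(triethylsilyloxy)cyclobutene (racemate, relative configuration drawn) | C#C[C@@]1(O[Si](CC)(CC)CC)C=C[C@]1(O[Si](CC)(CC)CC)C#C
F6 | step 3 | dilithium bis-acetylide of F5 (racemate, relative configuration drawn) | [Li]C#C[C@@]1(O[Si](CC)(CC)CC)C=C[C@]1(O[Si](CC)(CC)CC)C#C[Li]
F7 | step 2 | 3-(phenylselanyl)cyclobutane-1,2-dione (racemic) | O=C1CC([Se]c2ccccc2)C1=O
F8 | step 2 | 3-(phenylseleninyl)cyclobutane-1,2-dione | O=C1CC([Se](=O)c2ccccc2)C1=O
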